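The data stem from a simulated flask with made-up constants, noise included.

| flask | J | Q | G | remark | time |
|---|---|---|---|---|---|
| south | 0.050 M | 0.075 M | 0.010 M | run made earlier |  |
| south-east | 0.070 M | 0.075 M | 0.010 M | run made earlier |  |
| east | 0.11 M | 0.075 M | 0.010 M | run made earlier |  |
| zeta | 0.050 M | 0.0750 M | 0.0100 M (in portions, 4, over 25 min) | first portion at the start, last at 25 min | 40 min |
| theta | 0.050 M (fed, over 25 min) | 0.0750 M | 0.0100 M | all else is in the flask from the start; the feed brings no volume worth counting | 40 min |
| epsilon | 0.050 M | 0.0750 M | 0.0100 M (fed, over 25 min) | all else is in the flask from the start; the feed brings no volume worth counting | 40 min |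
| delta | 0.050 M | 0.0750 M | 0.0100 M | everything together at the start | 40 min |

| run | time / min | D / % | L / % | J / % |
|---|---|---|---|---|
| south | 2.00 | 43.6 | 12.1 | 39.4 |
| south | 3.00 | 50.0 | 12.7 | 31.4 |
| south | 5.00 | 52.6 | 12.2 | 22.6 |
| south | 8.00 | 49.0 | 12.0 | 16.5 |
| south | 15.0 | 37.9 | 12.1 | 12.2 |
| south | 25.0 | 29.6 | 12.5 | 9.0 |
| south-east | 6.00 | 48.4 | 9.4 | 25.6 |
| south-east | 12.0 | 39.7 | 10.5 | 19.2 |
| south-east | 20.0 | 31.9 | 10.3 | 15.6 |
| south-east | 25.0 | 27.5 | 9.7 | 14.7 |
| south-east | 30.0 | 25.1 | 9.5 | 14.9 |
| south-east | 40.0 | 22.5 | 10.0 | 11.9 |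
| east | 2.50 | 40.5 | 7.3 | 47.5 |
| east | 8.00 | 36.3 | 7.2 | 37.2 |
| east | 15.0 | 28.3 | 7.7 | 34.2 |
| east | 20.0 | 25.1 | 7.1 | 33.3 |
| east | 30.0 | 19.8 | 7.0 | 32.5 |
| east | 40.0 | 17.2 | 8.1 | 31.2 |

(standard deviation of a reading: 0.5 percentage points)

- what was read earlier has a scatter of 0.5 percentage points, one standard deviation

- the best flask by share of D in D plus L; "all alike" if 1.5 percentage points covers them all (zeta / theta / epsilon / delta / all alike)
- share of D in D plus L at the end, zeta
- share of D in D plus L at the end, theta
- share of D in D plus L at the end, epsilon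
- share of D in D plus L at the end, delta

We decide to follow G rather than D. L stands at 12.1% at the first south reading and at 12.0% at 8.00 min, so its making ends early. It takes 60.0% of G in the south run and 79.2% in the east run. We assume that the rest of G goes a rival way with Q, and we fold the charges into a split number N, equal to s·c(J)/c(Q): the parts of G that go to L for each part going the other way. Here s, the selectivity factor, is read from south as 2.25. Is one number enough? East reads 2.60, so s holds to within that gap, and N says nothing of D.

For delta, N is 1.50. Borrowing D from the south-east run at its last reading and L from south, our estimate of the share for delta is 65.2%. In theta, J arrives at a steady rate, so G of lifetime τ meets a c(J) of about that rate times τ. Taking τ as 2.00 min, the time of the first south reading, we estimate N in theta at 0.120, less than in delta. Our estimate for theta is then L near 2.14% and, with the same borrowed D, a share near 91.3%. Zeta and epsilon give G to J that is falling, as south shows with J at 16.5% by 8.00 min, so we place them between.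

The forecast names theta at 90%, on the ground that “J is low while G is fresh”, and gives 84% for zeta, 86% for epsilon and 64% for delta. For theta our estimate differs from it, 91.3% against 90%.

The best flask is theta at 99.1%, ahead of epsilon at 75.3%, zeta at 74.2% and delta at 65.3%.

    J + Q ⇌ D (K = 110 M⁻¹, k = 7.66 M⁻¹ min⁻¹)
    G + Q → X (k = 63.1 M⁻¹ min⁻¹)
    J + G → L (k = 160 M⁻¹ min⁻¹)
    D ⇌ E (K = 3.01, k = 0.0676 min⁻¹)

The half-life of G by the path to X taken by itself, at the charges of delta, is 0.15 min, which makes τ 0.211 min, and theta is charged with the same Q. With s this gives theta 0.250% of L, against 0.271% in the flask. For one more flask like theta but with 0.12 M of J the same reckoning gives 0.246% of L, and that flask holds 0.258%.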